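The earlier runs and the new flask are calculated for an exercise, and the scatter is random.

Start with the easy step: a steady feed of starting complex into incoming ligand, one ligand taking one complex. We count the flask below, and the two questions stand with it.

| setting | north-east | east | south-east | flask |
|---|---|---|---|---|
| starting complex | 0.13 M (fed, over 20 min) | 0.13 M (fed, over 20 min) | 0.20 M (fed, over 20 min) | 0.13 M (fed, over 20 min) |
| incoming ligand | 0.34 equiv | 0.75 equiv | 0.50 equiv | 0.500 equiv |
| protic impurity | 0.039 M | 0.039 M | 0.039 M | 0.0390 M |
| remark | run made earlier; the fed solution adds 0.50 times the starting volume | run made earlier; the fed solution adds 0.50 times the starting volume | run made earlier; the fed solution adds 0.50 times the starting volume | the fed solution adds 0.50 times the starting volume |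
| time |  |  |  | 20 min |

| run | time / min | starting complex / % | complex with two exchanged / % |
|---|---|---|---|
| north-east | 1.33 | 5.3 | 0.5 |
| north-east | 2.00 | 6.3 | 0.1 |
| north-east | 4.00 | 10.7 | 1.0 |
| north-east | 6.00 | 14.9 | 2.2 |
| north-east | 10.0 | 23.6 | 4.6 |
| north-east | 15.0 | 37.4 | 5.4 |
| east | 1.33 | 3.9 | 0 |
| east | 2.00 | 4.9 | 1.3 |
| east | 4.00 | 7.2 | 4.2 |
| east | 6.00 | 9.9 | 8.0 |
| east | 10.0 | 16.3 | 12.8 |
| east | 15.0 | 26.4 | 16.8 |
| south-east | 3.00 | 6.0 | 2.3 |
| south-east | 6.00 | 10.3 | 6.0 |
| south-east | 10.0 | 19.9 | 9.3 |
| south-east | 12.0 | 24.3 | 10.3 |
| south-east | 15.0 | 32.6 | 11.4 |

(each reading ± 0.3 percentage points)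

* part of the starting complex that has reacted at 20 min
* share of the unused incoming ligand that is free and not bound as idle adduct, at 20 min

- amounts are per litre of the starting volume; all of the dose is in the solution fed
- percentages count the whole charge, also what has not yet gone in
- the earlier runs do not show how much of incoming ligand is bound; that part of a forecast is a guess

With the ligand step by itself, the flask's charge lets 50.0% of the starting complex react. The north-east run shows that this count is too small: at 15.0 min, fed minus present reads 37.6%, more than its ligand charge of 34.0%. So we add the protic impurity as a second one-to-one taker, which gives 30.0% more. Their sum is the reach, the charge of the two takers over the starting complex charged, each taker counted against one starting complex 80.0%: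

reach = 0.500 equiv + 0.0390 M / 0.13 M = 80.0%

The rest, including the second exchange, we do not model. We read it as the share of the reach taken at 15.0 min. That share is 0.588 in the north-east run (reach 64.0%). In the east run it is 0.463 (reach 105%). Interpolating to the reach of our flask gives a share of 0.539, so we reckon 43.1% taken at that time.

Replacing the curve by its mean rate carries this to 57.5% at 20 min. But the last north-east interval reads at 0.894 of that run's mean rate, and with that correction our own figure is 55.9%, a share of 0.699. The readings give us no figure for the free share.

The forecast says 53% reacted, below our figure, and 60% free, adding: “The free share isn't constrained by the data”.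

The flask gives 53.8% reacted and 37.1% free.

    protic impurity + starting complex → quenched substrate (k = 0.0320 L mol⁻¹ s⁻¹)
    complex with one exchanged + incoming ligand → leaving ligand + complex with two exchanged (k = 0.0700 L mol⁻¹ s⁻¹)
    starting complex + complex with one exchanged → side product (k = 0.00750 L mol⁻¹ s⁻¹)
    leaving ligand + incoming ligand ⇌ idle adduct, settled at all times (K = 47.0 L mol⁻¹)
    starting complex + incoming ligand → leaving ligand + complex with one exchanged (k = 0.140 L mol⁻¹ s⁻¹)

The flask's reacted part lies within the tolerance of the forecast's number, while its free share is 23 percentage points lower. Incoming ligand is the limiting reagent in the flask: at 20.0 min, 3.8% of its charge stands unbound, less than the unbound part of either other reactant. The part reacted in the flask is 0.672 of its reach. In the neighbour with 0.120 equiv of incoming ligand, the reach is 42.0%, and 34.1% reacted, a share of 0.812.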